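## Retrosynthetic overview
1. The target comes from its 4-O-methyl tetronate by O-demethylation. That ether is cut at C15–C16 (reductive allyl–alkyl coupling) into a C1–C15 furyl allylic acetate and a C16–C25 iodo-ylidene-tetronate.
2. The key cut is C21–C22, inside the tetronate. The butenolide opens to a cis γ-keto-β-methoxy-enoate, which comes from a C16–C21 Weinreb amide (acyl carbon) and β-lithio-β-methoxymethacrylate. This metallated enol ether is a masked acyl anion at C22, so two carbonyl-type acceptor carbons are joined.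
3. C18 comes from methyl hydrogen (R)-3-methylglutarate. It stays β to every carbonyl up to ring closure and cannot epimerise.
4. (R)-Linalool supplies C6–C15, the C8 stereocentre and the alkene. C5–C6 is made by hydroboration and B-alkyl Suzuki coupling with 3-(bromomethyl)furan. C15 is activated by E-selective SeO2 oxidation.
5. Rings: the furan is bought. A δ-lactone is made and reopened (steps 4–5). The butenolide is the only ring built for the target (step 8).

Assumption: atoms are labelled in the usual furanosesterterpene way (furan C1–C4, chain C5–C20 with methyls C9/C14/C19, tetronic acid C21–C25), the target is (8S,12E,18S,20Z), and 1, 2 and 7 are bought (1 and 7 in high ee).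

## Route

Step 1
Reactants: 1 (R)-linalool; 2 3-(bromomethyl)furan
Product: 4 (4S)-1-(furan-3-yl)-4,8-dimethylnon-7-en-4-ol, via B-alkyl-9-BBN borane 3 (not isolated)
Conditions: 9-BBN (1.2 equiv), THF, 0 °C → rt; then 2, PdCl2(dppf) (5 mol %), K3PO4 (3 M aq), THF/DMF, 50 °C
Reagents that add atoms: none
Why: 9-BBN hydroborates only the monosubstituted alkene (anti-Markovnikov), and the primary B-alkyl group is then passed in a B-alkyl Suzuki–Miyaura coupling to the β-hydrogen-free furylmethyl-palladium species from 2, while C8 comes unchanged from the chiral pool (R→S only through CIP ranking).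

Step 2
Reactants: 4 (4S)-1-(furan-3-yl)-4,8-dimethylnon-7-en-4-ol
Product: 5 (2E,6S)-9-(furan-3-yl)-2,6-dimethylnon-2-ene-1,6-diol
Conditions: SeO2 (0.3 equiv), t-BuOOH (2.5 equiv, decane), salicylic acid (10 mol %), CH2Cl2, 0 °C → rt
Reagents that add atoms: tert-butyl hydroperoxide CC(C)(C)OO (oxygen, relayed by catalytic selenium dioxide O=[Se]=O)
Why: The catalytic SeO2 allylic oxidation (ene reaction, then [2,3]-sigmatropic shift) oxygenates the methyl group trans to the chain of the only alkene, which fixes the 12E geometry with C15 functionalised.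

Step 3
Reactants: 5 (2E,6S)-9-(furan-3-yl)-2,6-dimethylnon-2-ene-1,6-diol
Product: 6 (2E,6S)-9-(furan-3-yl)-6-hydroxy-2,6-dimethylnon-2-en-1-yl acetate
Conditions: Ac2O (1.1 equiv), pyridine, CH2Cl2, 0 °C
Reagents that add atoms: acetic anhydride CC(=O)OC(C)=O
Why: This is a chemoselective O-acylation, because the primary allylic alcohol reacts while the hindered tertiary alcohol is inert without DMAP.

Step 4
Reactants: 7 methyl hydrogen (R)-3-methylglutarate
Product: 9 (4S)-4-methyloxan-2-one, via (S)-5-hydroxy-3-methylpentanoic acid 8 (not isolated)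
Conditions: LiBH4, THF, 0 → 50 °C; then 3 M HCl, rt
Reagents that add atoms: none
Why: The borohydride reduces the ester but not the lithium carboxylate formed first, and acid then lactonises, so the acid carbon becomes C21, the reduced carbon becomes C16, and the chiral-pool centre becomes (18S).

Step 5
Reactants: 9 (4S)-4-methyloxan-2-one
Product: 10 (3S)-5-hydroxy-N-methoxy-N,3-dimethylpentanamide
Conditions: MeNHOMe·HCl, AlMe3, CH2Cl2, 0 °C → rt
Reagents that add atoms: N,O-dimethylhydroxylamine hydrochloride CNOC.Cl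
Why: Weinreb aminolysis of the lactone with the aluminium amide opens the ring without touching the β-stereocentre.

Step 6
Reactants: 10 (3S)-5-hydroxy-N-methoxy-N,3-dimethylpentanamide
Product: 11 (3R)-5-iodo-N-methoxy-N,3-dimethylpentanamide
Conditions: I2, PPh3, imidazole, CH2Cl2, 0 °C
Reagents that add atoms: iodine II
Why: The Appel-type (Garegg–Samuelsson) iodination replaces the primary OH by SN2 before relactonisation can occur, and the descriptor change S→R is only a CIP effect.

Step 7
Reactants: 12 methyl propanoate; 13 methyl formate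
Product: 15 methyl (E)-3-methoxy-2-methylprop-2-enoate, via sodium formyl-ester enolate 14 (not isolated)
Conditions: NaH, THF, 0 °C → rt; then Me2SO4, DMF, rt
Reagents that add atoms: dimethyl sulfate COS(=O)(=O)OC
Why: A crossed Claisen formylation (the formate cannot enolise) followed by hard O-methylation gives mainly the favoured E β-methoxyacrylate, whose vinylic H lies cis to the ester.

Step 8
Reactants: 15 methyl (E)-3-methoxy-2-methylprop-2-enoate; 11 (3R)-5-iodo-N-methoxy-N,3-dimethylpentanamide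
Product: 18 (5Z)-5-[(2S)-4-iodo-2-methylbutylidene]-4-methoxy-3-methylfuran-2(5H)-one, via β-lithio acrylate 16 (not isolated), via cis keto ester 17 (not isolated)
Conditions: 15 (1.5 equiv), LDA (1.4 equiv), THF, −95 °C; 11, −95 → −70 °C; AcOH quench; crude, TsOH·H2O (10 mol %), toluene, reflux over 4 Å sieves (−MeOH)
Reagents that add atoms: none
Why: Proposed new method: deprotonating the only vinylic H of 15 (α to OMe, cis to the chelating ester) gives the metallated enol ether 16, a masked acyl anion at C22, which should acylate on Weinreb amide 11 through the chelated tetrahedral adduct without over-addition and so join the two acceptor carbons C21 and C22; because ketone and ester in 17 are held cis, acid-catalysed enol lactonisation with loss of MeOH closes the butenolide and equilibrates C20=C21 to the less crowded Z isomer, while C18 is never α to a carbonyl; the closest known chemistry is the tetronate synthesis from β-lithio-β-alkoxyacrylates and aldehydes, the Weinreb ketone synthesis, and the acid dehydration of γ-keto acid derivatives to γ-ylidenebutenolides.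

Step 9
Reactants: 18 (5Z)-5-[(2S)-4-iodo-2-methylbutylidene]-4-methoxy-3-methylfuran-2(5H)-one; 6 (2E,6S)-9-(furan-3-yl)-6-hydroxy-2,6-dimethylnon-2-en-1-yl acetate
Product: 19 (5Z)-5-[(2S,6E,10S)-13-(furan-3-yl)-10-hydroxy-2,6,10-trimethyltridec-6-en-1-ylidene]-4-methoxy-3-methylfuran-2(5H)-one
Conditions: NiCl2·glyme (10 mol %), 4,4′,4″-tri-tert-butylterpyridine (10 mol %), Zn (2 equiv), DMA/THF, 40 °C
Reagents that add atoms: none
Why: In this nickel-catalysed reductive cross-electrophile allyl–alkyl coupling the primary radical from 18 is captured by the syn-π-allylnickel from 6 and bonds at the unhindered CH2 terminus (C15), so 12E is kept and no basic organometallic meets the free OH, the lactone or C18.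

Step 10
Reactants: 19 (5Z)-5-[(2S,6E,10S)-13-(furan-3-yl)-10-hydroxy-2,6,10-trimethyltridec-6-en-1-ylidene]-4-methoxy-3-methylfuran-2(5H)-one
Product: 20 (5Z)-5-[(2S,6E,10S)-13-(furan-3-yl)-10-hydroxy-2,6,10-trimethyltridec-6-en-1-ylidene]-4-hydroxy-3-methylfuran-2(5H)-one
Conditions: EtSNa, DMF, rt → 40 °C; then 1 M HCl
Reagents that add atoms: none
Why: A soft thiolate demethylates the vinylogous methyl ester by SN2 (the leaving group is the stabilised tetronate anion), and this weakly basic medium leaves C18, the Z-alkene, the tertiary alcohol and the furan untouched.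

## Compound list
1 | (R)-linalool, (3R)-3,7-dimethylocta-1,6-dien-3-ol | CC(C)=CCC[C@@](C)(O)C=C | starting material
2 | 3-(bromomethyl)furan | BrCc1ccoc1 | starting material
3 | (3S)-1-(9-borabicyclo[3.3.1]nonan-9-yl)-3,7-dimethyloct-6-en-3-ol | CC(C)=CCC[C@@](C)(O)CCB1C2CCCC1CCC2 | intermediate
4 | (4S)-1-(furan-3-yl)-4,8-dimethylnon-7-en-4-ol | CC(C)=CCC[C@@](C)(O)CCCc1ccoc1 | intermediate
5 | (2E,6S)-9-(furan-3-yl)-2,6-dimethylnon-2-ene-1,6-diol | OC/C(C)=C/CC[C@@](C)(O)CCCc1ccoc1 | intermediate
6 | (2E,6S)-9-(furan-3-yl)-6-hydroxy-2,6-dimethylnon-2-en-1-yl acetate | CC(=O)OC/C(C)=C/CC[C@@](C)(O)CCCc1ccoc1 | intermediate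
7 | methyl hydrogen (R)-3-methylglutarate, (3R)-5-methoxy-3-methyl-5-oxopentanoic acid | OC(=O)C[C@@H](C)CC(=O)OC | starting material
8 | (S)-5-hydroxy-3-methylpentanoic acid | OC(=O)C[C@@H](C)CCO | intermediate
9 | (4S)-4-methyloxan-2-one | O=C1C[C@@H](C)CCO1 | intermediate
10 | (3S)-5-hydroxy-N-methoxy-N,3-dimethylpentanamide | CON(C)C(=O)C[C@@H](C)CCO | intermediate
11 | (3R)-5-iodo-N-methoxy-N,3-dimethylpentanamide | CON(C)C(=O)C[C@@H](C)CCI | intermediate
12 | methyl propanoate | CCC(=O)OC | starting material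
13 | methyl formate | COC=O | starting material
14 | sodium (E)-3-methoxy-2-methyl-3-oxoprop-1-en-1-olate | [Na+].[O-]/C=C(\C)C(=O)OC | intermediate
15 | methyl (E)-3-methoxy-2-methylprop-2-enoate | CO/C=C(\C)C(=O)OC | intermediate
16 | methyl (E)-3-lithio-3-methoxy-2-methylprop-2-enoate | CO/C([Li])=C(\C)C(=O)OC | intermediate
17 | methyl (2E,6R)-8-iodo-3-methoxy-2,6-dimethyl-4-oxooct-2-enoate | CO/C(C(=O)C[C@@H](C)CCI)=C(\C)C(=O)OC | intermediate
18 | (5Z)-5-[(2S)-4-iodo-2-methylbutylidene]-4-methoxy-3-methylfuran-2(5H)-one | CC1=C(OC)/C(=C/[C@@H](C)CCI)OC1=O | intermediate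
19 | (5Z)-5-[(2S,6E,10S)-13-(furan-3-yl)-10-hydroxy-2,6,10-trimethyltridec-6-en-1-ylidene]-4-methoxy-3-methylfuran-2(5H)-one | CC1=C(OC)/C(=C/[C@@H](C)CCC/C(C)=C/CC[C@@](C)(O)CCCc2ccoc2)OC1=O | intermediate
20 | (5Z)-5-[(2S,6E,10S)-13-(furan-3-yl)-10-hydroxy-2,6,10-trimethyltridec-6-en-1-ylidene]-4-hydroxy-3-methylfuran-2(5H)-one | CC1=C(O)/C(=C/[C@@H](C)CCC/C(C)=C/CC[C@@](C)(O)CCCc2ccoc2)OC1=O | target

## Step count and weak points
Total steps: 10. Longest linear sequence: 6 (7 → 9 → 10 → 11 → 18 → 19 → 20).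

**Step 8 is most at risk.** Reagent 16 may decompose faster than it acylates 11, or 17 may resist ring closure. The fallback sets out from 9 and comes back at 18, and it uses 16 in its proven mode, addition to an aldehyde.
- DIBAL-H reduces 9 to the lactol (4S)-4-methyloxan-2-ol F1.
- Two equivalents of 16 add to its open hydroxy-aldehyde form. The alkoxide lactonises in situ to 5-[(2S)-4-hydroxy-2-methylbutyl]-4-methoxy-3-methylfuran-2(5H)-one F2 (C5 epimers, of no consequence).
- The C5 anion (LDA, 2.2 equiv) is brominated with CBr4 to 5-bromo-5-[(2S)-4-hydroxy-2-methylbutyl]-4-methoxy-3-methylfuran-2(5H)-one F3.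
- DBU removes HBr to give (5Z)-5-[(2S)-4-hydroxy-2-methylbutylidene]-4-methoxy-3-methylfuran-2(5H)-one F4.
- I2/PPh3/imidazole then gives 18.

**Step 9 is second.** Either partner may dimerise, or branched or Z product may form. The fallback sets out from 5 and 18 and comes back at 19, and it replaces the sp3–sp3 coupling by olefination and selective reduction.
- MnO2 oxidises 5 to (2E,6S)-9-(furan-3-yl)-6-hydroxy-2,6-dimethylnon-2-enal F5.
- 18 and PPh3 in hot MeCN give [(3S,4Z)-4-(3-methoxy-4-methyl-5-oxofuran-2(5H)-ylidene)-3-methylbutyl]triphenylphosphonium iodide F6.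
- NaHMDS at −78 °C gives [(3S,4Z)-4-(3-methoxy-4-methyl-5-oxofuran-2(5H)-ylidene)-3-methylbutylidene]triphenylphosphorane F7.
- F7 reacts with F5 to give (5Z)-5-[(2S,4Z,6E,10S)-13-(furan-3-yl)-10-hydroxy-2,6,10-trimethyltrideca-4,6-dien-1-ylidene]-4-methoxy-3-methylfuran-2(5H)-one F8.
- Diimide (2-nitrobenzenesulfonyl hydrazide, Et3N) reduces only the disubstituted C15=C16 bond and gives 19.

**Step 1 is third.** The labile bromide 2 may hydrolyse or homocouple before the alkyl–alkyl Suzuki step. The fallback sets out from 1 and comes back at 4, and it reverses the roles of C5 and C6.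
- Borane 3 is oxidised (H2O2, NaOH) to (3R)-3,7-dimethyloct-6-ene-1,3-diol F9.
- TsCl/pyridine gives (3R)-3-hydroxy-3,7-dimethyloct-6-en-1-yl 4-methylbenzenesulfonate F10.
- F10 is displaced under Li2CuCl4 catalysis by (furan-3-ylmethyl)magnesium bromide F11 (from 2 and Mg, 2.2 equiv) to give 4.

## Further compounds
F1 | step 8 | (4S)-4-methyloxan-2-ol | OC1C[C@@H](C)CCO1
F2 | step 8 | 5-[(2S)-4-hydroxy-2-methylbutyl]-4-methoxy-3-methylfuran-2(5H)-one | CC1=C(OC)C(C[C@@H](C)CCO)OC1=O
F3 | step 8 | 5-bromo-5-[(2S)-4-hydroxy-2-methylbutyl]-4-methoxy-3-methylfuran-2(5H)-one | CC1=C(OC)C(Br)(C[C@@H](C)CCO)OC1=O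
F4 | step 8 | (5Z)-5-[(2S)-4-hydroxy-2-methylbutylidene]-4-methoxy-3-methylfuran-2(5H)-one | CC1=C(OC)/C(=C/[C@@H](C)CCO)OC1=O
F5 | step 9 | (2E,6S)-9-(furan-3-yl)-6-hydroxy-2,6-dimethylnon-2-enal | O=C/C(C)=C/CC[C@@](C)(O)CCCc1ccoc1
F6 | step 9 | [(3S,4Z)-4-(3-methoxy-4-methyl-5-oxofuran-2(5H)-ylidene)-3-methylbutyl]triphenylphosphonium iodide | CC1=C(OC)/C(=C/[C@@H](C)CC[P+](c2ccccc2)(c2ccccc2)c2ccccc2)OC1=O.[I-]
F7 | step 9 | [(3S,4Z)-4-(3-methoxy-4-methyl-5-oxofuran-2(5H)-ylidene)-3-methylbutylidene]triphenylphosphorane | CC1=C(OC)/C(=C/[C@@H](C)CC=P(c2ccccc2)(c2ccccc2)c2ccccc2)OC1=O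
F8 | step 9 | (5Z)-5-[(2S,4Z,6E,10S)-13-(furan-3-yl)-10-hydroxy-2,6,10-trimethyltrideca-4,6-dien-1-ylidene]-4-methoxy-3-methylfuran-2(5H)-one | CC1=C(OC)/C(=C/[C@@H](C)C/C=C\C(C)=C\CC[C@@](C)(O)CCCc2ccoc2)OC1=O
F9 | step 1 | (3R)-3,7-dimethyloct-6-ene-1,3-diol | CC(C)=CCC[C@@](C)(O)CCO
F10 | step 1 | (3R)-3-hydroxy-3,7-dimethyloct-6-en-1-yl 4-methylbenzenesulfonate | CC(C)=CCC[C@@](C)(O)CCOS(=O)(=O)c1ccc(C)cc1
F11 | step 1 | (furan-3-ylmethyl)magnesium bromide | Br[Mg]Cc1ccoc1
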